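Two questions rest on two runs, oak and maple, which differ in reagent charge, so begin by subtracting them.

all flasks: left-handed substrate 0.13 M; right-handed substrate 0.13 M; precatalyst 0.16 mM
- oak: reagent 0.087 M; run made earlier
- maple: reagent 0.20 M; run made earlier
- flask: reagent 0.130 M

- oak (time / h: left-handed product / %): 0.500: 1.8; 1.00: 4.2; 2.00: 8.1; 4.00: 10.5; 8.00: 12.3
- maple (time / h: left-handed product / %): 0.500: 3.8; 1.00: 8.2; 2.00: 12.6; 4.00: 16.2; 8.00: 19.5

(readings scatter by 0.3 percentage points)

1. factor on the rate of making left-handed product when 5.0% of the left-handed substrate and right-handed substrate together are converted if reagent is charged twice over
2. factor on the rate when 5.0% of the left-handed substrate and right-handed substrate together are converted if precatalyst is charged at 0.030 mM instead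

- catalyst is single-handed; left-handed substrate and right-handed substrate are mirror images of each other, charged as a racemate, each of them at the stated concentration
- reactions considered so far: 2 reagent -> homo dimer; reagent + catalyst + right-handed substrate -> catalyst + right-handed product; reagent + catalyst + left-handed substrate -> catalyst + left-handed product; precatalyst <-> catalyst
- no earlier run changes the charge of precatalyst; that part of a forecast is a guess

Maple's last reading exceeds oak's, so call the left-handed product gained per extra reagent charged the marginal yield: 0.166 as read after 8.00 h. Oak's whole charge bought 0.368 per reagent, more than the marginal yield, so reagent pays worse where more of it stands, as a second-order loss to homo dimer implies. Add the flask's extra reagent to oak as a correction, and my reckoning puts left-handed product near 15.0% at that time.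

Now guess, with no run to test it, that the yield scales with precatalyst: the load share 0.188 cuts it to 0.0311. If the hands share the conversion equally, reaching the asked conversion costs 0.209 M of reagent at that price, more than the charge of 0.130 M, so on my reckoning the lower charge goes deep into its reagent, and I put its rate factor below the load share.

The forecast says 1.8 and 0.03, the latter “while reagent dimerises away”.

The simulation gives 1.78 and 0.0862.

    2 reagent → homo dimer (k = 2.12 /M/h)
    reagent + catalyst + right-handed substrate → catalyst + right-handed product (k = 14300 /M²/h)
    reagent + catalyst + left-handed substrate → catalyst + left-handed product (k = 30100 /M²/h)
    precatalyst ⇌ catalyst (K = 0.550, k = 1.85 /h)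

This flask holds 15.0% left-handed product after 6.00 h and 17.3% after 60.0 h, against the 15.0% that the marginal yield gave for 8.00 h. Of the three simulated removals, the largest single effect on this flask's rate at the asked conversion, reached after 0.576 h, comes from the back reaction of catalyst to precatalyst, though it is not the main reason for that rate. The run with that back reaction taken away gives 1.74 times the actual rate, whereas the run without the path to homo dimer, which is a part of the story, gives 1.30 times.

Readings and results are calculated from invented constants, and the scatter is random.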